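Readings and results stem from a simulated flask for an exercise, and the scatter is random.

1. In this closed, stirred vessel, substrate and initiator stay the same, and the charge of coupling partner changes from flask to flask.

in all of them: substrate 0.10 M; initiator 4.9 mol%
- cedar: coupling partner 0.031 equiv; run made earlier
- oak: coupling partner 0.70 equiv; run made earlier
- Monday's: coupling partner 0.0500 equiv; time 25 min
- Thursday's: coupling partner 0.100 equiv; time 25 min
- Tuesday's: coupling partner 0.200 equiv; time 25 min
- Sunday's: coupling partner 0.400 equiv; time 25 min
- Saturday's: coupling partner 0.800 equiv; time 25 min

- cedar (time / min: target / %, substrate / %): 3.00: 2.3, 8.4; 6.00: 3.1, 4.1; 8.00: 2.2, 4.8; 12.0: 3.8, 1.0; 15.0: 2.1, 0; 20.0: 0, 0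
- oak (time / min: target / %, substrate / %): 1.33: 69.8, 6.6; 2.50: 68.3, 4.7; 4.00: 68.8, 1.4; 6.00: 67.5, 1.1; 10.0: 66.8, 0.5; 20.0: 66.5, 0

(each reading ± 1 percentage point)

- a species is counted by the substrate in it: one homo dimer or side product counts as two
- amounts and yields of target count crystals too
- given per volume of solution although it is solid: crystals
- steps that have been proposed: initiator -> 2 initiating radical; substrate + initiating radical -> chain carrier; coupling partner + chain carrier -> target + initiating radical; 2 initiating radical -> ended chains; 2 substrate -> homo dimer; substrate + target -> side product; crystals <-> target
- "hardly changes" means that all values lie within two and a half points (for a concentration: within two and a half percent of the largest)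

- amount of target at the end, in percent of the substrate charged for Monday's, Thursday's, Tuesday's, Sunday's, Saturday's, in this order
- how the row runs (hardly changes / rises, then falls / rises all the way / falls, then rises / falls all the way)

2. At oak's first reading, 1.33 min, target stands at 69.8% on a partner charge of 0.70 equiv. The substrate found in neither target nor substrate is 23.6%, less than the target. So while partner lasts, target is made quickly, and the partner looks like the limiting reagent.

3. Oak's last reading is 66.5%, which is 95.0% of its partner charge. I call this the kept share: target at the end per partner charged. My first estimate is charge times kept share.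

4. But substrate + target makes side product, and substrate lingers longer at low charge: at 6.00 min cedar reads 4.1%, more than oak's 1.1%. Oak's share may therefore flatter Monday's. Averaging cedar's 6 target readings gives a share of 72.6%, a rough figure, with a scatter of 1 percentage point on a charge of 0.031 equiv. I use it for Monday's and expect 3.63%.

5. Saturday's raises another doubt: its spare substrate, 20.0%, is less than what oak had lost elsewhere by its first reading. If Saturday's loses as much, 76.4% remains for target. The kept share gives 76.0%, just below that figure, so I keep it.

6. Does a longer run matter? Oak reads 66.8% at 10.0 min and 66.5% at 20.0 min, with substrate at 0%, so I expect no further change by the asked time.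

7. Each step along the row multiplies the charge by 2.00, while the kept share differs from end to end by a factor of 1.31, a smaller factor, so I expect the row to rise at each step.

8. The forecast, reasoning that “the target first approaches the partner charged”, gives 3.6%, 7.4%, 15%, 33% and 77%, and says the row rises all the way.

9. The flasks give 3.52%, 7.82%, 17.6%, 37.4% and 78.8%: the row rises all the way.

    initiator → 2 initiating radical (k = 0.00210 s⁻¹)
    substrate + initiating radical → chain carrier (k = 9.80 × 10⁵ M⁻¹ s⁻¹)
    coupling partner + chain carrier → target + initiating radical (k = 1.50 × 10⁵ M⁻¹ s⁻¹)
    2 initiating radical → ended chains (k = 8.00 × 10⁸ M⁻¹ s⁻¹)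
    2 substrate → homo dimer (k = 0.210 M⁻¹ s⁻¹)
    substrate + target → side product (k = 0.0510 M⁻¹ s⁻¹)
    crystals ⇌ target, rate k7*(cs7 - [target]) while solid is left; crystals form when [target] > cs7 (solubility = 6.10 mM, k = 0.0830 s⁻¹)

10. Monday's keeps 70.4% of its partner charge, less than oak's 95.0%, and Saturday's keeps 98.5%, more than oak's. With the partner held at its charge, Monday's ends at 81.8% instead of 3.52%, which makes depletion of the partner the main reason for that low figure. Held the same way, Saturday's ends at 82.7% instead of 78.8%, where depletion is one part of the story, and these two held flasks stand 0.90 points apart.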